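The route rests on a [5+2] annulation that closes the seven-membered ring (ring C) across the two one-carbon bridges of a chrysanthenone-type bicyclo[3.1.1]heptenone (rings A and B), exploiting their 1,3-syn disposition on the cyclobutane. The five-carbon partner is the cyclobutanone carbonyl plus a β-ketophosphonate on the neighbouring quaternary bridge carbon; the two-carbon partner is the lithium enolate of isobutyraldehyde. In one operation, reversible aldol addition joins the CMe2 carbon to the cyclobutane carbon, and an irreversible intramolecular Horner–Wadsworth–Emmons olefination joins the future methacrylate-bearing carbon to the ring CH2. The bicyclic precursor arises from an intramolecular vinylketene–alkene [2+2] cycloaddition of a geranate-derived acid.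

Key step: step 10

Remark: methyl (2E)-geranate (1) and the trimethylsilyl enol ether of isobutyraldehyde (15) are taken as purchased; the silyloxy stereocentre made in step 2 is a temporary control element that is erased in step 8.

Locants: in tricyclo[5.4.0.0(2,8)]undecane names, C1 and C8 are the cyclobutane CH atoms that carry the C9–C10–C11 bridge (ring B), C2 is the cyclobutane carbon bonded to C3 (CMe2), C7 is the quaternary cyclobutane carbon, and C3–C6 complete ring C.

Step 1
Reactants: 1 methyl (2E)-3,7-dimethylocta-2,6-dienoate (methyl geranate)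
Product: 3 methyl (2E,6E)-3,7-dimethyl-8-oxoocta-2,6-dienoate, via allylic alcohol 2 (not isolated)
Conditions: SeO2 (cat.), t-BuOOH, salicylic acid (cat.), CH2Cl2, rt; then MnO2, CH2Cl2, rt
Reagents that add atoms: tert-butyl hydroperoxide, CC(C)(C)OO
Why: Selenium dioxide allylic oxidation (ene reaction, then [2,3]-sigmatropic shift) should attack the (E)-methyl group of the electron-rich trisubstituted alkene and leave the conjugated enoate alone, and MnO2 takes the allylic alcohol on to the (E)-enal.

Step 2
Reactants: 3 methyl (2E,6E)-3,7-dimethyl-8-oxoocta-2,6-dienoate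
Product: 4 methyl (2E,6E,8S)-8-hydroxy-3,7-dimethylnona-2,6-dienoate
Conditions: Me2Zn, (−)-MIB [(2S)-3-exo-morpholinoisoborneol, 10 mol%], toluene, 0 °C to rt; aqueous work-up
Reagents that add atoms: dimethylzinc, C[Zn]C
Why: Amino-alcohol-catalysed enantioselective 1,2-addition of the dialkylzinc to the enal should set the (S)-carbinol centre by catalyst control, the ester being inert to the organozinc reagent.

Step 3
Reactants: 4 methyl (2E,6E,8S)-8-hydroxy-3,7-dimethylnona-2,6-dienoate
Product: 5 methyl (2E,6E,8S)-8-(tert-butyldimethylsilyloxy)-3,7-dimethylnona-2,6-dienoate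
Conditions: TBSCl, imidazole, DMF, rt
Reagents that add atoms: tert-butyldimethylsilyl chloride, CC(C)(C)[Si](C)(C)Cl
Why: Standard silylation protects the secondary alcohol against the acid chloride chemistry of step 5 and provides the bulky allylic ether that directs the cycloaddition.

Step 4
Reactants: 5 methyl (2E,6E,8S)-8-(tert-butyldimethylsilyloxy)-3,7-dimethylnona-2,6-dienoate
Product: 6 (2E,6E,8S)-8-(tert-butyldimethylsilyloxy)-3,7-dimethylnona-2,6-dienoic acid
Conditions: LiOH, THF–MeOH–H2O, 50 °C; then 1 M HCl to pH 3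
Reagents that add atoms: lithium hydroxide, [Li+].[OH-]
Why: Saponification of the β,β-disubstituted enoate should give the acid without touching the secondary silyl ether or the alkene geometry.

Step 5
Reactants: 6 (2E,6E,8S)-8-(tert-butyldimethylsilyloxy)-3,7-dimethylnona-2,6-dienoic acid
Product: 9 7-[(1S)-1-(tert-butyldimethylsilyloxy)ethyl]-7-methyl-2-methylidenebicyclo[3.1.1]heptan-6-one (7-methyl syn to the C2–C4 bridge), via acid chloride 7 (not isolated), via vinylketene 8 (not isolated)
Conditions: (COCl)2, DMF (cat.), CH2Cl2, 0 °C to rt; concentrate; then Et3N, toluene, 110 °C, slow addition at high dilution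
Reagents that add atoms: none
Why: Dehydrochlorination at the γ-methyl group syn to the acyl chloride gives the vinylketene, whose intramolecular ketene–alkene [2+2] cycloaddition (carbonyl carbon to the alkene CH, ketene α-carbon to the cation-stabilising disubstituted carbon) should close the bicyclo[3.1.1]heptan-6-one with retention of the (E)-alkene geometry, while the (S)-silyloxy centre, reacting with its C–O bond in the alkene plane (inside-alkoxy model), directs the ketene to one alkene face and so fixes the absolute configuration of the three ring stereocentres, the minor diastereomer being removed by chromatography.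

Step 6
Reactants: 9 7-[(1S)-1-(tert-butyldimethylsilyloxy)ethyl]-7-methyl-2-methylidenebicyclo[3.1.1]heptan-6-one
Product: 10 7-[(1S)-1-(tert-butyldimethylsilyloxy)ethyl]-2,7-dimethylbicyclo[3.1.1]hept-2-en-6-one
Conditions: RuHCl(CO)(PPh3)3 (5 mol%), toluene, 90 °C
Reagents that add atoms: none
Why: Metal hydride-catalysed alkene isomerisation should move the exocyclic double bond into the ring, the trisubstituted C2=C3 alkene being thermodynamically preferred and the bridgehead direction being closed by Bredt's rule.

Step 7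
Reactants: 10 7-[(1S)-1-(tert-butyldimethylsilyloxy)ethyl]-2,7-dimethylbicyclo[3.1.1]hept-2-en-6-one
Product: 11 7-[(1S)-1-hydroxyethyl]-2,7-dimethylbicyclo[3.1.1]hept-2-en-6-one
Conditions: HF·pyridine, THF, 0 °C to rt
Reagents that add atoms: none
Why: Fluoride-mediated desilylation under weakly acidic conditions frees the alcohol without exposing the strained, non-enolisable cyclobutanone to base.

Step 8
Reactants: 11 7-[(1S)-1-hydroxyethyl]-2,7-dimethylbicyclo[3.1.1]hept-2-en-6-one
Product: 12 7-acetyl-2,7-dimethylbicyclo[3.1.1]hept-2-en-6-one (7-methyl syn to the C2–C4 bridge)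
Conditions: Dess–Martin periodinane, CH2Cl2, rt
Reagents that add atoms: none
Why: Dess–Martin oxidation converts the directing carbinol into the methyl ketone under neutral conditions, erasing the temporary stereocentre and leaving a single enantiomer of the diketone.

Step 9
Reactants: 12 7-acetyl-2,7-dimethylbicyclo[3.1.1]hept-2-en-6-one
Product: 14 diethyl [2-(2,7-dimethyl-6-oxobicyclo[3.1.1]hept-2-en-7-yl)-2-oxoethyl]phosphonate, via keto phosphonite 13 (not isolated)
Conditions: LiN(SiMe3)2 (2.2 equiv), THF, −78 °C; ClP(OEt)2, −78 °C to rt; AcOH; then air, rt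
Reagents that add atoms: diethyl chlorophosphite, CCOP(Cl)OCC; dioxygen, O=O
Why: The methyl ketone is the only enolisable position (cyclobutanone α-carbons are bridgeheads, the other α-carbon is quaternary), so its lithium enolate should be C-phosphinylated by the trivalent phosphorus chloride and the β-keto phosphonite oxidised by air to the β-keto phosphonate.

Step 10
Reactants: 14 diethyl [2-(2,7-dimethyl-6-oxobicyclo[3.1.1]hept-2-en-7-yl)-2-oxoethyl]phosphonate; 15 2-methyl-1-(trimethylsilyloxy)prop-1-ene
Product: 18 2-hydroxy-3,3,7,11-tetramethyltricyclo[5.4.0.0(2,8)]undeca-4,10-dien-6-one, via lithium enolate 16 (not isolated), via dilithium aldolate 17 (not isolated)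
Conditions: 15, MeLi, THF, 0 °C to rt (gives 16); 14, LiN(SiMe3)2 (1.05 equiv), THF, −78 °C; add 16 (1.3 equiv), −78 to 0 °C; AcOH, −40 °C
Reagents that add atoms: none
Why: The lithium enolate 16 adds reversibly to the strained, non-enolisable cyclobutanone carbonyl of the lithium phosphonoenolate of 14 (crossed aldol addition), forming the bond from the CMe2 carbon to C2 and unmasking a neopentyl aldehyde, which the phosphonate carbanion captures in an intramolecular Horner–Wadsworth–Emmons olefination that forms the C4=C5 bond and expels lithium diethyl phosphate. The closest known reaction type is the tandem carbonyl-addition/Horner–Wadsworth–Emmons annulation (domino Michael–olefination syntheses of cyclohexenes), used here as a formal [5+2] annulation. Ring C is closed by 7-exo-trig attack of the phosphonate carbanion on the aldehyde followed by syn-elimination from the oxaphosphetane, the ring enforcing the Z-alkene. The only new stereocentre, the tertiary carbinol C2, is controlled by the ring closure itself: only the aldolate formed on the face syn to the C7 side chain can reach the phosphonate, while the other adduct returns by retro-aldol cleavage and is funnelled through. The step needs chemoselectivity for the cyclobutanone over the side-chain ketone, secured by ring strain and by prior conversion of that ketone into its enolate, and it needs the olefination to outrun aldol oligomerisation and base-induced opening of the cyclobutanolate, secured by a small excess of preformed, proton-free enolate and a cold acidic quench.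

Step 11
Reactants: 18 2-hydroxy-3,3,7,11-tetramethyltricyclo[5.4.0.0(2,8)]undeca-4,10-dien-6-one
Product: 19 (4R)-2-hydroxy-3,3,7,11-tetramethyl-4-(4,4,5,5-tetramethyl-1,3,2-dioxaborolan-2-yl)tricyclo[5.4.0.0(2,8)]undec-10-en-6-one
Conditions: B2pin2, Cu(OH)2 (5 mol%), C2-symmetric 6,6'-bis(1-hydroxy-2,2-dimethylpropyl)-2,2'-bipyridine (6 mol%), AcOH (6 mol%), H2O, rt
Reagents that add atoms: bis(pinacolato)diboron, CC1(C)OB(OC1(C)C)B1OC(C)(C)C(C)(C)O1
Why: Copper-catalysed enantioselective conjugate borylation places boron on the enone β-carbon next to the CMe2 centre, and since the two faces of ring C differ only through the remote bridge, the chiral bipyridine ligand (antipode selected for boron delivery to the face that gives 4R) should set this centre by catalyst control, while the base-free aqueous medium avoids retro-aldol opening of the tertiary cyclobutanol.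

Step 12
Reactants: 19 (4R)-2-hydroxy-3,3,7,11-tetramethyl-4-(pinacolatoboryl)tricyclo[5.4.0.0(2,8)]undec-10-en-6-one
Product: 20 methyl (4R)-3,3,7,11-tetramethyl-6-oxo-4-(pinacolatoboryl)tricyclo[5.4.0.0(2,8)]undec-10-en-2-yl oxalate
Conditions: ClC(O)CO2Me, Et3N, DMAP (cat.), CH2Cl2, 0 °C to rt
Reagents that add atoms: methyl chlorooxoacetate, COC(=O)C(=O)Cl
Why: The very reactive oxalyl half-chloride should acylate the hindered tertiary cyclobutanol, the only hydroxyl present, under mild amine catalysis and so avoid the strong base that a xanthate would require.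

Step 13
Reactants: 20 methyl (4R)-3,3,7,11-tetramethyl-6-oxo-4-(pinacolatoboryl)tricyclo[5.4.0.0(2,8)]undec-10-en-2-yl oxalate
Product: 22 (4R)-4-hydroxy-3,3,7,11-tetramethyltricyclo[5.4.0.0(2,8)]undec-10-en-6-one, via deoxygenated boronate 21 (not isolated)
Conditions: Bu3SnH, AIBN (cat.), toluene, 100 °C; then NaBO3·4H2O, THF–H2O, rt
Reagents that add atoms: sodium perborate, [Na+].[O-]OB=O
Why: Stannyl-radical fragmentation of the tertiary methyl oxalate (oxalate variant of the Barton–McCombie deoxygenation) gives the cyclobutyl radical at C2, which can take up hydrogen only on the face away from ring C, so the CH centre forms with the ring-imposed configuration, and perborate then oxidises the C–B bond with retention to the (4R)-alcohol.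

Step 14
Reactants: 22 (4R)-4-hydroxy-3,3,7,11-tetramethyltricyclo[5.4.0.0(2,8)]undec-10-en-6-one
Product: 23 (4R,6R)-6-hydroxy-3,3,7,11-tetramethyltricyclo[5.4.0.0(2,8)]undec-10-en-4-yl 2-methylprop-2-enoate
Conditions: methacrolein (5 equiv), SmI2 (30 mol%), THF, −10 °C
Reagents that add atoms: methacrolein, CC(=C)C=O
Why: In the Evans–Tishchenko reduction the samarium-bound hemiacetal formed from the C4 alkoxide and methacrolein delivers hydride intramolecularly to the C6 ketone through a six-membered transition state, which should give the 1,3-anti diol as its C4 mono-methacrylate and thus set the (6R) centre and differentiate the two oxygens in one step.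

Step 15
Reactants: 23 (4R,6R)-6-hydroxy-3,3,7,11-tetramethyltricyclo[5.4.0.0(2,8)]undec-10-en-4-yl 2-methylprop-2-enoate
Product: 24 (4R,6R)-3,3,7,11-tetramethyl-6-(2-methylpropanoyloxy)tricyclo[5.4.0.0(2,8)]undec-10-en-4-yl 2-methylprop-2-enoate
Conditions: i-PrCOCl, pyridine, DMAP (cat.), CH2Cl2, 0 °C to rt
Reagents that add atoms: isobutyryl chloride, CC(C)C(=O)Cl
Why: DMAP-catalysed acylation esterifies the remaining secondary alcohol, and acyl migration is not expected because the two oxygens are trans on ring C.

Step 16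
Reactants: 24 (4R,6R)-3,3,7,11-tetramethyl-6-(2-methylpropanoyloxy)tricyclo[5.4.0.0(2,8)]undec-10-en-4-yl 2-methylprop-2-enoate
Product: 25 (1R,2S,4R,6R,7R,8R)-3,3,7,11-tetramethyl-6-(2-methylpropanoyloxy)-9-oxotricyclo[5.4.0.0(2,8)]undec-10-en-4-yl 2-methylprop-2-enoate (CNP0214356.1)
Conditions: CrO3, 3,5-dimethylpyrazole, CH2Cl2, −20 °C
Reagents that add atoms: chromium trioxide, O=[Cr](=O)=O
Why: Allylic oxidation with the CrO3–3,5-dimethylpyrazole complex (the pinene-to-verbenone type oxidation) should convert C9, the only allylic methylene, into the enone carbonyl, the esters and the electron-poor methacrylate alkene being inert to the electrophilic oxidant; it is placed last because a C9 ketone beside an oxygenated C2 would open the cyclobutane by retro-aldol cleavage.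

Compound list
1 | methyl (2E)-3,7-dimethylocta-2,6-dienoate (methyl geranate) | COC(=O)/C=C(C)/CCC=C(C)C | starting material
2 | methyl (2E,6E)-8-hydroxy-3,7-dimethylocta-2,6-dienoate (not isolated) | COC(=O)/C=C(C)/CC/C=C(C)/CO | intermediate
3 | methyl (2E,6E)-3,7-dimethyl-8-oxoocta-2,6-dienoate | COC(=O)/C=C(C)/CC/C=C(C)/C=O | intermediate
4 | methyl (2E,6E,8S)-8-hydroxy-3,7-dimethylnona-2,6-dienoate | COC(=O)/C=C(C)/CC/C=C(C)/[C@@H](O)C | intermediate
5 | methyl (2E,6E,8S)-8-(tert-butyldimethylsilyloxy)-3,7-dimethylnona-2,6-dienoate | COC(=O)/C=C(C)/CC/C=C(C)/[C@@H](O[Si](C)(C)C(C)(C)C)C | intermediate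
6 | (2E,6E,8S)-8-(tert-butyldimethylsilyloxy)-3,7-dimethylnona-2,6-dienoic acid | OC(=O)/C=C(C)/CC/C=C(C)/[C@@H](O[Si](C)(C)C(C)(C)C)C | intermediate
7 | acid chloride of 6 (not isolated) | ClC(=O)/C=C(C)/CC/C=C(C)/[C@@H](O[Si](C)(C)C(C)(C)C)C | intermediate
8 | vinylketene, (6E,8S)-8-(tert-butyldimethylsilyloxy)-7-methyl-3-methylidenenona-1,6-dien-1-one (not isolated) | O=C=CC(=C)CC/C=C(C)/[C@@H](O[Si](C)(C)C(C)(C)C)C | intermediate
9 | 7-[(1S)-1-(tert-butyldimethylsilyloxy)ethyl]-7-methyl-2-methylidenebicyclo[3.1.1]heptan-6-one, 7-methyl syn to the C2–C4 bridge, ring configuration as in the SMILES | C[C@H](O[Si](C)(C)C(C)(C)C)[C@@]1(C)[C@@H]2CCC(=C)[C@H]1C2=O | intermediate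
10 | 7-[(1S)-1-(tert-butyldimethylsilyloxy)ethyl]-2,7-dimethylbicyclo[3.1.1]hept-2-en-6-one | C[C@H](O[Si](C)(C)C(C)(C)C)[C@@]1(C)[C@@H]2CC=C(C)[C@H]1C2=O | intermediate
11 | 7-[(1S)-1-hydroxyethyl]-2,7-dimethylbicyclo[3.1.1]hept-2-en-6-one | C[C@H](O)[C@@]1(C)[C@@H]2CC=C(C)[C@H]1C2=O | intermediate
12 | 7-acetyl-2,7-dimethylbicyclo[3.1.1]hept-2-en-6-one, 7-methyl syn to the C2–C4 bridge | CC(=O)[C@@]1(C)[C@@H]2CC=C(C)[C@H]1C2=O | intermediate
13 | diethyl [2-(2,7-dimethyl-6-oxobicyclo[3.1.1]hept-2-en-7-yl)-2-oxoethyl]phosphonite (not isolated) | CCOP(OCC)CC(=O)[C@@]1(C)[C@@H]2CC=C(C)[C@H]1C2=O | intermediate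
14 | diethyl [2-(2,7-dimethyl-6-oxobicyclo[3.1.1]hept-2-en-7-yl)-2-oxoethyl]phosphonate | CCOP(=O)(OCC)CC(=O)[C@@]1(C)[C@@H]2CC=C(C)[C@H]1C2=O | intermediate
15 | 2-methyl-1-(trimethylsilyloxy)prop-1-ene | CC(C)=CO[Si](C)(C)C | starting material
16 | lithium 2-methylprop-1-en-1-olate (not isolated) | CC(C)=C[O-].[Li+] | intermediate
17 | dilithium aldolate: phosphonoenolate of 14 carrying a 6-oxido-6-(1,1-dimethyl-2-oxoethyl) group, new substituent syn to the C7 side chain (not isolated) | [Li+].[Li+].CCOP(=O)(OCC)C=C([O-])[C@@]1(C)[C@@H]2CC=C(C)[C@H]1[C@]2([O-])C(C)(C)C=O | intermediate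
18 | 2-hydroxy-3,3,7,11-tetramethyltricyclo[5.4.0.0(2,8)]undeca-4,10-dien-6-one, hydroxyl on the face of the C9–C11 bridge | C1=CC(=O)[C@@]2(C)[C@@H]3CC=C(C)[C@H]2[C@]3(O)C1(C)C | intermediate
19 | (4R)-2-hydroxy-3,3,7,11-tetramethyl-4-(4,4,5,5-tetramethyl-1,3,2-dioxaborolan-2-yl)tricyclo[5.4.0.0(2,8)]undec-10-en-6-one | CC1(C)OB(OC1(C)C)[C@@H]1CC(=O)[C@@]2(C)[C@@H]3CC=C(C)[C@H]2[C@]3(O)C1(C)C | intermediate
20 | methyl (4R)-3,3,7,11-tetramethyl-6-oxo-4-(pinacolatoboryl)tricyclo[5.4.0.0(2,8)]undec-10-en-2-yl oxalate | CC1(C)OB(OC1(C)C)[C@@H]1CC(=O)[C@@]2(C)[C@@H]3CC=C(C)[C@H]2[C@]3(OC(=O)C(=O)OC)C1(C)C | intermediate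
21 | (4R)-3,3,7,11-tetramethyl-4-(pinacolatoboryl)tricyclo[5.4.0.0(2,8)]undec-10-en-6-one (not isolated) | CC1(C)OB(OC1(C)C)[C@@H]1CC(=O)[C@@]2(C)[C@@H]3CC=C(C)[C@H]2[C@@H]3C1(C)C | intermediate
22 | (4R)-4-hydroxy-3,3,7,11-tetramethyltricyclo[5.4.0.0(2,8)]undec-10-en-6-one | O[C@@H]1CC(=O)[C@@]2(C)[C@@H]3CC=C(C)[C@H]2[C@@H]3C1(C)C | intermediate
23 | (4R,6R)-6-hydroxy-3,3,7,11-tetramethyltricyclo[5.4.0.0(2,8)]undec-10-en-4-yl 2-methylprop-2-enoate | C=C(C)C(=O)O[C@@H]1C[C@@H](O)[C@@]2(C)[C@@H]3CC=C(C)[C@H]2[C@@H]3C1(C)C | intermediate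
24 | (4R,6R)-3,3,7,11-tetramethyl-6-(2-methylpropanoyloxy)tricyclo[5.4.0.0(2,8)]undec-10-en-4-yl 2-methylprop-2-enoate | C=C(C)C(=O)O[C@@H]1C[C@@H](OC(=O)C(C)C)[C@@]2(C)[C@@H]3CC=C(C)[C@H]2[C@@H]3C1(C)C | intermediate
25 | (1R,2S,4R,6R,7R,8R)-3,3,7,11-tetramethyl-6-(2-methylpropanoyloxy)-9-oxotricyclo[5.4.0.0(2,8)]undec-10-en-4-yl 2-methylprop-2-enoate (CNP0214356.1) | C=C(C)C(=O)O[C@@H]1C[C@@H](OC(=O)C(C)C)[C@@]2(C)[C@@H]3C(=O)C=C(C)[C@H]2[C@@H]3C1(C)C | target

Total step count: 16. Longest linear sequence: 16 steps (from 1).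

Steps most likely to fail

Step 10. Retro-aldol cleavage of the congested aldolate may outrun ring closure, the aldehyde enolate may self-condense, or the cyclobutanolate may fragment on warming. The fallback reverses the order of the two bond formations and sets out from 14. An intermolecular Horner–Wadsworth–Emmons reaction with isobutyraldehyde (LiCl, DBU, MeCN, rt) should give 2,7-dimethyl-7-[(2E)-4-methylpent-2-enoyl]bicyclo[3.1.1]hept-2-en-6-one F1. Its only acidic site is the γ-methine, so LDA (THF, −78 °C) should form the extended enolate, which can reach the cyclobutanone only through its γ-carbon (α-attack would create a bicyclo[2.1.1]hexane) in an intramolecular vinylogous aldol addition. A cold acetic acid quench returns the route at 18.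

Step 11. Boryl-copper addition to the β-neopentyl enone may be slow or poorly face-selective, and any alkoxide formed may open the cyclobutanol. The fallback sets out from 18. Catalytic asymmetric nucleophilic epoxidation (t-BuOOH, La(OiPr)3, BINOL of the appropriate handedness for F2 as drawn, Ph3As=O, THF) should give (4S)-4,5-epoxy-2-hydroxy-3,3,7,11-tetramethyltricyclo[5.4.0.0(2,8)]undec-10-en-6-one F2. Acylation with methyl chlorooxoacetate (Et3N, DMAP) should give its C2 methyl oxalate F3. Bu3SnH and AIBN in toluene at 100 °C should then cleave both the tertiary oxalate and the Cα–O bond of the α,β-epoxy ketone, returning the route at 22.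

Step 14. Samarium diiodide may reduce or couple the enal before the trivalent samarium catalyst forms, the enal may polymerise, or retro-aldol equilibration of 22 may scramble C4. The fallback sets out from 22. Acylation with methacrylic anhydride (Sc(OTf)3 cat., MeCN, −20 °C) should give (4R)-3,3,7,11-tetramethyl-6-oxotricyclo[5.4.0.0(2,8)]undec-10-en-4-yl 2-methylprop-2-enoate F4. Corey–Bakshi–Shibata reduction ((S)-Me-oxazaborolidine, catecholborane, toluene, −78 °C) of the ketone flanked by the quaternary C7 and the C5 methylene should then set (6R) by reagent control and return the route at 23.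

Further compounds
F1 | step 10 | 2,7-dimethyl-7-[(2E)-4-methylpent-2-enoyl]bicyclo[3.1.1]hept-2-en-6-one | CC(C)/C=C/C(=O)[C@@]1(C)[C@@H]2CC=C(C)[C@H]1C2=O
F2 | step 11 | (4S)-4,5-epoxy-2-hydroxy-3,3,7,11-tetramethyltricyclo[5.4.0.0(2,8)]undec-10-en-6-one | O4[C@@H]1[C@H]4C(=O)[C@@]2(C)[C@@H]3CC=C(C)[C@H]2[C@]3(O)C1(C)C
F3 | step 11 | methyl (4S)-4,5-epoxy-3,3,7,11-tetramethyl-6-oxotricyclo[5.4.0.0(2,8)]undec-10-en-2-yl oxalate | O4[C@@H]1[C@H]4C(=O)[C@@]2(C)[C@@H]3CC=C(C)[C@H]2[C@]3(OC(=O)C(=O)OC)C1(C)C
F4 | step 14 | (4R)-3,3,7,11-tetramethyl-6-oxotricyclo[5.4.0.0(2,8)]undec-10-en-4-yl 2-methylprop-2-enoate | C=C(C)C(=O)O[C@@H]1CC(=O)[C@@]2(C)[C@@H]3CC=C(C)[C@H]2[C@@H]3C1(C)C
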